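**Plan**

1. Retrosynthesis: the two phenol acetals are cut first. The quinone ring is then cut at C3–C4, C1–C8a and C1–C2 into an aryl(methoxy)carbene chromium complex (C4 on C4a of the hydroquinone ring), one CO ligand (C1) and a terminal alkyne (C3–H, C2) that already carries the cyclobutyl angelate. The ester C–O bond and the alkynyl–carbinol bond are cut last.
2. Enabling feature: the quinone ring has one substituent only, with H on C3 between C2 and the C4 carbonyl, and is fused to a benzenoid ring in which C8a is a free ortho position next to C4a. The equal oxygens on C5 and C8 make that ring symmetric, so either sense of alkyne insertion ends in the same quinone.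
3. Forward: 2,2-dimethylcyclobutanone (ring bought) → R alkynol → angelate; hydroquinone → bis-acetal → carbene complex. Benzannulation with oxidative work-up closes the quinone ring, the only ring made in the route; acid then frees the naphthazarin.
4. Stereochemistry: the single stereocentre (R) comes from a ligand-controlled enantioselective alkynylation of the ketone and is a spectator afterwards. The Z-enoate comes from angelic acid and is kept by acylation free of nucleophilic catalysts.

Key step: step 7

Assumption: 2,2-dimethylcyclobutanone is taken as purchasable, and the (R,R)-salen ligand is taken to give the R carbinol in step 1; if a pilot run shows the opposite sense, the (S,S)-ligand is used with no other change.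

Step 1
Reactants: 1 2,2-dimethylcyclobutan-1-one; 2 ethynyl(trimethyl)silane
Product: 4 (1R)-2,2-dimethyl-1-[(trimethylsilyl)ethynyl]cyclobutan-1-ol, via alkynylzinc 3 (not isolated)
Conditions: 2 (3 equiv), Me2Zn (3 equiv), (R,R)-N,N'-bis(3,5-di-tert-butylsalicylidene)cyclohexane-1,2-diamine (20 mol%), toluene, rt, 1 h; then 1, rt, 48 h; aq NH4Cl
Reagents that add atoms: none
Why: enantioselective addition of an alkynylzinc to a ketone under zinc–salen catalysis, in which the zinc centre activates the strained, reactive cyclobutanone and the phenolate oxygens deliver the alkynylzinc; the carbonyl faces are distinguished by the quaternary C2 against the CH2 at C4, and the ligand antipode sets the R carbinol.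

Step 2
Reactants: 4 (1R)-2,2-dimethyl-1-[(trimethylsilyl)ethynyl]cyclobutan-1-ol
Product: 5 (1R)-1-ethynyl-2,2-dimethylcyclobutan-1-ol
Conditions: K2CO3 (0.2 equiv), MeOH, rt
Reagents that add atoms: none
Why: base-catalysed protodesilylation of a silylalkyne by methanol, which touches neither the tertiary alcohol nor the stereocentre.

Step 3
Reactants: 6 angelic acid, (2Z)-2-methylbut-2-enoic acid (two molecules per molecule of product)
Product: 7 angelic anhydride, (2Z)-2-methylbut-2-enoic anhydride
Conditions: 6 (2.0 equiv), DCC (1.0 equiv), CH2Cl2, 0 °C to rt; filter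
Reagents that add atoms: angelic acid (the second molecule of 6), C/C=C(/C)C(=O)O
Why: carbodiimide dehydration condenses two molecules of the carboxylic acid to the symmetric anhydride through the O-acylisourea, without base or nucleophilic catalyst, so the Z double bond is not put at risk.

Step 4
Reactants: 5 (1R)-1-ethynyl-2,2-dimethylcyclobutan-1-ol; 7 angelic anhydride
Product: 9 (1R)-1-ethynyl-2,2-dimethylcyclobutyl (2Z)-2-methylbut-2-enoate, via lithium alkoxide 8 (not isolated)
Conditions: LiN(SiMe3)2 (1.05 equiv), THF, −78 °C; then 7 (1.3 equiv), −78 to 0 °C; aq NH4Cl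
Reagents that add atoms: none
Why: O-acylation of a preformed lithium tertiary alkoxide by an anhydride is the standard way to esterify hindered propargylic carbinols, one equivalent of base removes only the O–H, and the absence of nucleophilic amine catalysts avoids the addition–elimination path from angelate to tiglate; the C–O bond at the stereocentre is not broken.

Step 5
Reactants: 10 hydroquinone
Product: 11 1,4-bis(methoxymethoxy)benzene
Conditions: NaH (2.4 equiv), DMF, 0 °C; MOMCl (2.4 equiv), 0 °C to rt
Reagents that add atoms: chloromethyl methyl ether, COCCl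
Why: Williamson-type O-alkylation of the bis-phenoxide by an α-chloro ether.

Step 6
Reactants: 11 1,4-bis(methoxymethoxy)benzene
Product: 14 pentacarbonyl{[2,5-bis(methoxymethoxy)phenyl](methoxy)methylidene}chromium, via aryllithium 12 (not isolated), via lithium acyl chromate 13 (not isolated)
Conditions: n-BuLi (1.1 equiv), THF, 0 °C, 1 h; Cr(CO)6 (1.0 equiv), THF, 0 °C to rt; evaporate; Me3OBF4 (1.5 equiv), CH2Cl2, 0 °C to rt
Reagents that add atoms: chromium hexacarbonyl, O=C=[Cr](=C=O)(=C=O)(=C=O)(=C=O)=C=O; trimethyloxonium tetrafluoroborate, C[O+](C)C.F[B-](F)(F)F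
Why: directed ortho-metalation by a methoxymethoxy group followed by the Fischer carbene synthesis, that is, aryllithium addition to a CO ligand and O-methylation of the acyl chromate by the Meerwein salt.

Step 7
Reactants: 14 pentacarbonyl{[2,5-bis(methoxymethoxy)phenyl](methoxy)methylidene}chromium; 9 (1R)-1-ethynyl-2,2-dimethylcyclobutyl (2Z)-2-methylbut-2-enoate
Product: 16 (1R)-1-[5,8-bis(methoxymethoxy)-1,4-dioxo-1,4-dihydronaphthalen-2-yl]-2,2-dimethylcyclobutyl (2Z)-2-methylbut-2-enoate, via naphthol tricarbonylchromium complex 15 (not isolated)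
Conditions: 14 (1.3 equiv), 9 (1.0 equiv), THF (0.05 M), 50 °C, 16 h, argon; then (NH4)2Ce(NO3)6 (7 equiv), MeCN/H2O, 0 °C, 30 min
Reagents that add atoms: water, O
Why: Thermal loss of a cis CO from 14 lets alkyne 9 insert into the Cr=C bond so that its terminal CH carbon bonds to the carbene carbon (the C3–C4 bond); CO insertion then gives a chromium-bound vinylketene, whose ketene carbon (C1) closes onto the free ortho carbon of the aryl ring (the C1–C8a bond), and tautomerisation gives naphthol complex 15, which tetravalent cerium oxidises to the quinone while stripping the metal. The closest known reaction type is the Dötz benzannulation of aryl(methoxy)carbene pentacarbonylchromium complexes with terminal alkynes followed by (NH4)2Ce(NO3)6 oxidation to 1,4-naphthoquinones. The one ring closed, the six-membered quinone ring, is closed by 6π-electrocyclisation of the dienylketene in a formal [3+2+1] assembly, the aryl C4a–C8a bond serving as one π-component. No new stereocentre is formed and none of the four bonds to the cyclobutyl carbinol carbon is touched, so the R configuration and the Z-enoate should pass through unchanged. The step needs the phenol pathway to win over furan, indene or cyclobutenone formation, which the donor solvent THF, the moderate temperature and the ortho-alkoxy aryl group favour, and it needs closure at the only free ortho carbon, which is secured because the other ortho carbon carries a methoxymethoxy group; the sense of alkyne insertion does not affect the constitution because the 5,8-dioxygenated ring is symmetric. The oxidation should stop at the 1,4-quinone because the free p-methoxynaphthol ring is by far the more electron-rich one and the quinone formed deactivates the bis-acetal ring.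

Step 8
Reactants: 16 (1R)-1-[5,8-bis(methoxymethoxy)-1,4-dioxo-1,4-dihydronaphthalen-2-yl]-2,2-dimethylcyclobutyl (2Z)-2-methylbut-2-enoate
Product: 17 (1R)-1-(5,8-dihydroxy-1,4-dioxo-1,4-dihydronaphthalen-2-yl)-2,2-dimethylcyclobutyl (2Z)-2-methylbut-2-enoate
Conditions: 3 M aq HCl/THF (1:4), rt
Reagents that add atoms: none
Why: acid hydrolysis of the two aryl methoxymethyl acetals, eased by the peri quinone carbonyls, frees the naphthazarin, while the tertiary ester resists ionisation because its cation would sit on a cyclobutane carbon attached to the electron-poor quinone; no bond to the stereocentre is broken.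

**Compound list**

1 | 2,2-dimethylcyclobutan-1-one | CC1(C)CCC1=O | starting material
2 | ethynyl(trimethyl)silane | C#C[Si](C)(C)C | starting material
3 | methyl[(trimethylsilyl)ethynyl]zinc (formed in the flask) | C[Zn]C#C[Si](C)(C)C | intermediate
4 | (1R)-2,2-dimethyl-1-[(trimethylsilyl)ethynyl]cyclobutan-1-ol | O[C@]1(C#C[Si](C)(C)C)CCC1(C)C | intermediate
5 | (1R)-1-ethynyl-2,2-dimethylcyclobutan-1-ol | O[C@]1(C#C)CCC1(C)C | intermediate
6 | angelic acid, (2Z)-2-methylbut-2-enoic acid | C/C=C(/C)C(=O)O | starting material
7 | angelic anhydride, (2Z)-2-methylbut-2-enoic anhydride | C/C=C(/C)C(=O)OC(=O)/C(C)=C\C | intermediate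
8 | lithium (1R)-1-ethynyl-2,2-dimethylcyclobutan-1-olate (formed in the flask) | [Li+].[O-][C@]1(C#C)CCC1(C)C | intermediate
9 | (1R)-1-ethynyl-2,2-dimethylcyclobutyl (2Z)-2-methylbut-2-enoate | C/C=C(/C)C(=O)O[C@]1(C#C)CCC1(C)C | intermediate
10 | hydroquinone | Oc1ccc(O)cc1 | starting material
11 | 1,4-bis(methoxymethoxy)benzene | COCOc1ccc(OCOC)cc1 | intermediate
12 | [2,5-bis(methoxymethoxy)phenyl]lithium (formed in the flask) | [Li]c1cc(OCOC)ccc1OCOC | intermediate
13 | lithium [2,5-bis(methoxymethoxy)benzoyl]pentacarbonylchromate (formed in the flask) | [Li+].[O-]C(c1cc(OCOC)ccc1OCOC)=[Cr](=C=O)(=C=O)(=C=O)(=C=O)=C=O | intermediate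
14 | pentacarbonyl{[2,5-bis(methoxymethoxy)phenyl](methoxy)methylidene}chromium | COC(c1cc(OCOC)ccc1OCOC)=[Cr](=C=O)(=C=O)(=C=O)(=C=O)=C=O | intermediate
15 | tricarbonylchromium complex of (1R)-1-[1-hydroxy-4-methoxy-5,8-bis(methoxymethoxy)naphthalen-2-yl]-2,2-dimethylcyclobutyl (2Z)-2-methylbut-2-enoate (formed in the flask) | C/C=C(/C)C(=O)O[C@]1(c2cc(OC)c3c(OCOC)ccc(OCOC)c3c2O)CCC1(C)C.O=C=[Cr](=C=O)=C=O | intermediate
16 | (1R)-1-[5,8-bis(methoxymethoxy)-1,4-dioxo-1,4-dihydronaphthalen-2-yl]-2,2-dimethylcyclobutyl (2Z)-2-methylbut-2-enoate | C/C=C(/C)C(=O)O[C@]1(C2=CC(=O)c3c(OCOC)ccc(OCOC)c3C2=O)CCC1(C)C | intermediate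
17 | (1R)-1-(5,8-dihydroxy-1,4-dioxo-1,4-dihydronaphthalen-2-yl)-2,2-dimethylcyclobutyl (2Z)-2-methylbut-2-enoate | C/C=C(/C)C(=O)O[C@]1(C2=CC(=O)c3c(O)ccc(O)c3C2=O)CCC1(C)C | target

**Totals**

Total step count: 8. Longest linear sequence: 5 steps (steps 1, 2, 4, 7, 8); the anhydride branch is step 3 and the arene branch is steps 5 and 6.

**Three steps most likely to fail**

Step 7. The tertiary ester may ionise or shift to the neighbouring oxygen once the free ortho-naphthol of 15 is formed, and the hindered alkyne may divert the vinylketene away from the phenol pathway. The fallback sets out from 5 and comes back at 16; it moves the acylation behind the ring construction. Compound 5 is silylated (Et3SiOTf, 2,6-lutidine, CH2Cl2, 0 °C) to triethyl{[(1R)-1-ethynyl-2,2-dimethylcyclobutyl]oxy}silane F1. F1 and 14 are taken through the same benzannulation and (NH4)2Ce(NO3)6 work-up, by way of the tricarbonylchromium complex of 2-[(1R)-2,2-dimethyl-1-(triethylsilyloxy)cyclobutyl]-4-methoxy-5,8-bis(methoxymethoxy)naphthalen-1-ol F2, to 2-[(1R)-2,2-dimethyl-1-(triethylsilyloxy)cyclobutyl]-5,8-bis(methoxymethoxy)naphthalene-1,4-dione F3. HF·pyridine in THF at 0 °C frees 2-[(1R)-1-hydroxy-2,2-dimethylcyclobutyl]-5,8-bis(methoxymethoxy)naphthalene-1,4-dione F4, whose only free hydroxyl is the tertiary one. F4 is acylated with 7 under Sc(OTf)3 catalysis (MeCN, −20 °C) to give 16.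

Step 1. Facial selectivity in alkynyl transfer to a dialkyl ketone may be too low, and uncatalysed addition to the reactive cyclobutanone may erode it further. The fallback sets out from 1 and comes back at 5; it takes the stereocentre from a Sharpless epoxidation instead. Horner–Wadsworth–Emmons olefination of 1 (triethyl phosphonoacetate, NaH, THF) should give ethyl (2E)-(2,2-dimethylcyclobutylidene)acetate F5, the ester turning away from the gem-dimethyl carbon. Reduction with i-Bu2AlH (CH2Cl2, −78 °C) should give (2E)-2-(2,2-dimethylcyclobutylidene)ethan-1-ol F6. Sharpless asymmetric epoxidation (Ti(OiPr)4, D-(−)-diethyl tartrate, t-BuOOH, 4 Å sieves, CH2Cl2, −20 °C) should give [(2R,3R)-4,4-dimethyl-1-oxaspiro[2.3]hexan-2-yl]methanol F7; the facial sense is derived by analogy with geraniol, where the L-(+)-tartrate gives the 2S,3S epoxide. PPh3/CCl4 with NaHCO3 should then give (2S,3R)-2-(chloromethyl)-4,4-dimethyl-1-oxaspiro[2.3]hexane F8. LiN(i-Pr)2 (3.3 equiv, THF, −78 to −30 °C) opens the epoxide by elimination and then removes HCl from the chloroalkene; the ring C–O bond is kept throughout, so 5 should be delivered with the R configuration.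

Step 4. The lithium alkoxide may revert to ketone and acetylide, acylation of the hindered oxygen may be slow, and the Z-enoate may drift to E. The fallback sets out from 5 and comes back at 9; it builds the Z double bond after the ester bond. Compound 5 is coupled with [bis(2,2,2-trifluoroethoxy)phosphoryl]acetic acid (DCC, CH2Cl2, via the phosphonoketene) to give (1R)-1-ethynyl-2,2-dimethylcyclobutyl [bis(2,2,2-trifluoroethoxy)phosphoryl]acetate F9. Methylation (NaH, MeI, THF, 0 °C) gives (1R)-1-ethynyl-2,2-dimethylcyclobutyl 2-[bis(2,2,2-trifluoroethoxy)phosphoryl]propanoate F10 as a mixture of epimers at the propanoate carbon. Still–Gennari olefination with acetaldehyde (KN(SiMe3)2, 18-crown-6, THF, −78 °C) should give the Z-enoate 9.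

**Further compounds**

F1 | step 7 | triethyl{[(1R)-1-ethynyl-2,2-dimethylcyclobutyl]oxy}silane | CC[Si](CC)(CC)O[C@]1(C#C)CCC1(C)C
F2 | step 7 | tricarbonylchromium complex of 2-[(1R)-2,2-dimethyl-1-(triethylsilyloxy)cyclobutyl]-4-methoxy-5,8-bis(methoxymethoxy)naphthalen-1-ol | CC[Si](CC)(CC)O[C@]1(c2cc(OC)c3c(OCOC)ccc(OCOC)c3c2O)CCC1(C)C.O=C=[Cr](=C=O)=C=O
F3 | step 7 | 2-[(1R)-2,2-dimethyl-1-(triethylsilyloxy)cyclobutyl]-5,8-bis(methoxymethoxy)naphthalene-1,4-dione | CC[Si](CC)(CC)O[C@]1(C2=CC(=O)c3c(OCOC)ccc(OCOC)c3C2=O)CCC1(C)C
F4 | step 7 | 2-[(1R)-1-hydroxy-2,2-dimethylcyclobutyl]-5,8-bis(methoxymethoxy)naphthalene-1,4-dione | O[C@]1(C2=CC(=O)c3c(OCOC)ccc(OCOC)c3C2=O)CCC1(C)C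
F5 | step 1 | ethyl (2E)-(2,2-dimethylcyclobutylidene)acetate | CCOC(=O)/C=C1\CCC1(C)C
F6 | step 1 | (2E)-2-(2,2-dimethylcyclobutylidene)ethan-1-ol | OC/C=C1\CCC1(C)C
F7 | step 1 | [(2R,3R)-4,4-dimethyl-1-oxaspiro[2.3]hexan-2-yl]methanol | O1[C@H](CO)[C@]12CCC2(C)C
F8 | step 1 | (2S,3R)-2-(chloromethyl)-4,4-dimethyl-1-oxaspiro[2.3]hexane | O1[C@H](CCl)[C@]12CCC2(C)C
F9 | step 4 | (1R)-1-ethynyl-2,2-dimethylcyclobutyl [bis(2,2,2-trifluoroethoxy)phosphoryl]acetate | O=C(CP(=O)(OCC(F)(F)F)OCC(F)(F)F)O[C@]1(C#C)CCC1(C)C
F10 | step 4 | (1R)-1-ethynyl-2,2-dimethylcyclobutyl 2-[bis(2,2,2-trifluoroethoxy)phosphoryl]propanoate | CC(C(=O)O[C@]1(C#C)CCC1(C)C)P(=O)(OCC(F)(F)F)OCC(F)(F)F
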